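**Retrosynthetic overview**
- The target is an oxane (ring A) joined through its fully substituted C6 (O, CH3, CH2) to C1 of a cyclohexane (ring B) that carries an axial Cl at C3 and an axial tertiary Br at C4.
- Late disconnections: the C–Cl and tertiary C–Br bonds of ring B go back to the ring-B alkene through its anti-epoxide (two trans-diaxial openings); ring A goes back to 6-endo bromoetherification of (R,R)-α-bisabolol.
- Key disconnection: the ring A–ring B bond, made by a one-flask, three-component union (lithiated (R)-sulcatyl 2,4,6-triisopropylbenzoate, (R)-cyclohexenyl boronic ester, peroxide oxygen) through a boronate 1,2-metallate rearrangement and C–B oxidation.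
- Enabling feature: ring-A C6 is a tertiary C–O carbon bonded directly to the secondary stereogenic ring-B C1, so the ring oxygen can be the residue of a C–B bond and ring-B C1 the migrating carbon of a boronate.
- Ring order: ring B first (ring-closing metathesis in the boronate fragment), then ring A (bromoetherification), then halogenation of ring B.

Key step: step 7

Remark: the SMILES is read as (3S,6R)-3-bromo-6-[(1R,3S,4S)-4-bromo-3-chloro-4-methylcyclohexyl]-2,2,6-trimethyloxane, with the ring-A substituent and the C4 methyl of ring B equatorial and the two ring-B halogens trans-diaxial; neopentyl glycol esters are used at boron because the hindered carbanion of step 7 needs an unhindered boron centre.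

**Route**

Step 1
Reactants: 1 allylmagnesium bromide (CH2=CHCH2MgBr, 1 M in Et2O)
Product: 3 2-allyl-5,5-dimethyl-1,3,2-dioxaborinane, via dimethyl allylboronate 2 (not isolated)
Conditions: B(OMe)3, Et2O, −78 °C to rt; then neopentyl glycol, rt; distillation
Reagents that add atoms: trimethyl borate COB(OC)OC; 2,2-dimethylpropane-1,3-diol (neopentyl glycol) OCC(C)(C)CO
Why: Borylation of a Grignard reagent with a trialkyl borate followed by transesterification with a 1,3-diol is the standard route to boronic esters and creates no stereocentre.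

Step 2
Reactants: 4 4-methylpent-4-en-1-ol
Product: 5 4-methylpent-4-en-1-yl N,N-diisopropylcarbamate
Conditions: i-Pr2NCOCl, Et3N, CH2Cl2, reflux
Reagents that add atoms: N,N-diisopropylcarbamoyl chloride CC(C)N(C(C)C)C(Cl)=O
Why: O-Carbamoylation of the primary alcohol installs the directing and leaving group for the asymmetric lithiation and creates no stereocentre.

Step 3
Reactants: 5 4-methylpent-4-en-1-yl N,N-diisopropylcarbamate; 3 2-allyl-5,5-dimethyl-1,3,2-dioxaborinane
Product: 8 5,5-dimethyl-2-[(4R)-7-methylocta-1,7-dien-4-yl]-1,3,2-dioxaborinane, via lithiated carbamate 6 (not isolated), via allyl boronate complex 7 (not isolated)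
Conditions: s-BuLi, (−)-sparteine, Et2O, −78 °C, 5 h; then 3, −78 °C, 1 h; then reflux, 16 h
Reagents that add atoms: none
Why: Sparteine-mediated enantioselective α-lithiation of the O-alkyl carbamate should give the configurationally stable (S)-organolithium, which is borylated with retention and then undergoes 1,2-metallate rearrangement with inversion (lithiation–borylation, a Matteson-type homologation), so the boron-bearing carbon is set (R) by the diamine.

Step 4
Reactants: 8 5,5-dimethyl-2-[(4R)-7-methylocta-1,7-dien-4-yl]-1,3,2-dioxaborinane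
Product: 9 5,5-dimethyl-2-[(1R)-4-methylcyclohex-3-en-1-yl]-1,3,2-dioxaborinane
Conditions: second-generation Grubbs catalyst RuCl2(=CHPh)(PCy3)(H2IMes) (2 mol %), CH2Cl2, 40 °C
Reagents that add atoms: none
Why: Ring-closing metathesis of the 1,7-diene should close ring B as the trisubstituted cyclohexene with loss of ethene and leaves the boron-bearing stereocentre untouched.

Step 5
Reactants: 10 6-methylhept-5-en-2-one (sulcatone)
Product: 11 (2R)-6-methylhept-5-en-2-ol
Conditions: (R)-selective ketoreductase (alcohol dehydrogenase of the Lactobacillus kefir type), NADP+ (cat.), i-PrOH, KH2PO4/K2HPO4 buffer pH 7, MgCl2, 30 °C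
Reagents that add atoms: none
Why: Enzymatic asymmetric reduction of the methyl ketone by an anti-Prelog alcohol dehydrogenase should deliver hydride from NADPH to the si face and give the (R)-carbinol, with propan-2-ol regenerating the cofactor.

Step 6
Reactants: 11 (2R)-6-methylhept-5-en-2-ol
Product: 13 (2R)-6-methylhept-5-en-2-yl 2,4,6-triisopropylbenzoate, via sodium alkoxide 12 (not isolated)
Conditions: NaH, THF, 0 °C; then 2,4,6-triisopropylbenzoyl chloride, 0 to 60 °C
Reagents that add atoms: 2,4,6-triisopropylbenzoyl chloride CC(C)c1cc(C(C)C)c(C(Cl)=O)c(C(C)C)c1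
Why: O-Acylation of the alkoxide with the hindered aroyl chloride gives the benzoate that directs α-lithiation and later acts as leaving group, with retention because the C–O bond is not touched.

Step 7
Reactants: 13 (2R)-6-methylhept-5-en-2-yl 2,4,6-triisopropylbenzoate; 9 5,5-dimethyl-2-[(1R)-4-methylcyclohex-3-en-1-yl]-1,3,2-dioxaborinane
Product: 17 (2R)-6-methyl-2-[(1R)-4-methylcyclohex-3-en-1-yl]hept-5-en-2-ol ((R,R)-α-bisabolol), via lithiated benzoate 14 (not isolated), via cyclohexenyl boronate complex 15 (not isolated), via tertiary boronic ester 16 (not isolated)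
Conditions: 13 (1.3 equiv), s-BuLi (1.25 equiv), TMEDA (6 equiv), cyclopentyl methyl ether (CPME), −60 °C, 2 h; then 9 (1.0 equiv), −60 °C, 2 h; then 50 °C, 12 h; then 2 M NaOH, 30% H2O2, THF, 0 °C to rt
Reagents that add atoms: hydrogen peroxide OO
Why: s-BuLi/TMEDA should remove the proton α to the benzoate oxygen of 13 with retention to give the configurationally stable tertiary α-oxy-organolithium 14, which adds to boron of 9 with retention to give boronate 15; on warming, the ring-B carbon migrates from boron to carbon anti-periplanar to the departing benzoate (1,2-metallate rearrangement: inversion at the carbenoid carbon, retention at the migrating carbon) to give the tertiary boronic ester 16, whose C–B bond is oxidised with retention in the same flask. The closest known reaction type is the lithiation–borylation of secondary dialkyl 2,4,6-triisopropylbenzoates with neopentyl glycol boronic esters to give tertiary boronic esters and tertiary alcohols. No ring is closed in this step. The carbinol stereocentre (R) is controlled only by the configuration of ester 13 and the ring-B stereocentre (R) only by that of boronic ester 9, so the relative configuration across the new bond follows from two stereospecific events and not from a facial preference. The step needs α-lithiation in preference to allylic deprotonation, which the coordinating carbonyl group of the benzoate and the low temperature secure, and capture of a hindered carbanion by a secondary alkylboron centre, which the unhindered neopentyl glycol ester and the excess diamine should secure; the two trisubstituted alkenes are inert to all reagents of the sequence.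

Step 8
Reactants: 17 (2R)-6-methyl-2-[(1R)-4-methylcyclohex-3-en-1-yl]hept-5-en-2-ol
Product: 19 (3S,6R)-3-bromo-2,2,6-trimethyl-6-[(1R)-4-methylcyclohex-3-en-1-yl]oxane, via side-chain bromonium ion 18 (not isolated)
Conditions: TBCO (1.1 equiv), MeNO2, 0 °C to rt, dark
Reagents that add atoms: 2,4,4,6-tetrabromocyclohexa-2,5-dien-1-one (TBCO) O=C1C(Br)=CC(Br)(Br)C=C1Br
Why: In this bromonium-induced 6-endo etherification (bromoetherification) bromonium formation is reversible at both trisubstituted alkenes, but only the side-chain bromonium 18 should be captured quickly, the hydroxyl opening it at the tertiary carbon (Markovnikov, anti) through a chair transition state in which the cyclohexenyl group is equatorial and the smaller methyl takes the axial site facing the axial methyl of the forming CMe2–O carbon, which places bromine equatorial and trans to the ring-B substituent and so sets C3 of ring A (S).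

Step 9
Reactants: 19 (3S,6R)-3-bromo-2,2,6-trimethyl-6-[(1R)-4-methylcyclohex-3-en-1-yl]oxane
Product: 20 (3S,6R)-3-bromo-2,2,6-trimethyl-6-[(1S,3R,6R)-6-methyl-7-oxabicyclo[4.1.0]heptan-3-yl]oxane
Conditions: L-fructose-derived Shi ketone (ent-Shi ketone, 30 mol %), Oxone (2KHSO5·KHSO4·K2SO4), K2CO3, Bu4NHSO4, MeCN–CH2(OMe)2, aq Na2B4O7/Na2EDTA buffer, pH 10.5, 0 °C
Reagents that add atoms: potassium peroxymonosulfate (KHSO5, active component of Oxone) [K+].[O-]S(=O)(=O)OO
Why: In this Shi epoxidation the dioxirane formed from the chiral ketone should transfer oxygen through a spiro transition state to the face of the ring-B alkene anti to the ring-A substituent (reagent control; the ketone series is the one that the spiro model predicts to give the cis-limonene-oxide-type isomer, methyl and side chain cis), which sets both epoxide carbons while the secondary bromide and the ether survive the buffered medium.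

Step 10
Reactants: 20 (3S,6R)-3-bromo-2,2,6-trimethyl-6-[(1S,3R,6R)-6-methyl-7-oxabicyclo[4.1.0]heptan-3-yl]oxane
Product: 21 (1S,2S,5R)-2-bromo-5-[(2R,5S)-5-bromo-2,6,6-trimethyloxan-2-yl]-2-methylcyclohexan-1-ol
Conditions: 48% aq HBr (1.2 equiv), CHCl3, 0 °C, 10 min
Reagents that add atoms: hydrogen bromide Br
Why: In this acid-promoted epoxide opening under Fürst–Plattner control ring B is locked by its equatorial tert-alkyl substituent and bromide attacks the tertiary carbon from the face opposite to oxygen, where the Markovnikov preference and the trans-diaxial requirement coincide, so inversion there should give the axial tertiary bromide and leave the axial secondary hydroxyl with its configuration.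

Step 11
Reactants: 21 (1S,2S,5R)-2-bromo-5-[(2R,5S)-5-bromo-2,6,6-trimethyloxan-2-yl]-2-methylcyclohexan-1-ol
Product: 24 deoxy isocaespitol, (3S,6R)-3-bromo-6-[(1R,3S,4S)-4-bromo-3-chloro-4-methylcyclohexyl]-2,2,6-trimethyloxane, via chlorosulfite 22 (not isolated), via bromonium chloride 23 (not isolated)
Conditions: SOCl2 (1.5 equiv), pyridine (2 equiv), CH2Cl2, −20 °C to rt
Reagents that add atoms: thionyl chloride O=S(Cl)Cl
Why: In this deoxychlorination with neighbouring-group participation the axial bromine, anti-periplanar to the chlorosulfite group of 22, should expel it to give the bridged bromonium ion 23, which chloride reopens trans-diaxially at the secondary carbon (Fürst–Plattner control in the locked chair), so that C–O is replaced by C–Cl with net retention and the tertiary bromide stays in place.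

**Compound list**
1 | allylmagnesium bromide | C=CC[Mg]Br | starting material
2 | dimethyl allylboronate | C=CCB(OC)OC | intermediate
3 | 2-allyl-5,5-dimethyl-1,3,2-dioxaborinane | C=CCB1OCC(C)(C)CO1 | intermediate
4 | 4-methylpent-4-en-1-ol | CC(=C)CCCO | starting material
5 | 4-methylpent-4-en-1-yl N,N-diisopropylcarbamate | CC(=C)CCCOC(=O)N(C(C)C)C(C)C | intermediate
6 | (1S)-1-lithio-4-methylpent-4-en-1-yl N,N-diisopropylcarbamate (sparteine complex) | [Li][C@H](OC(=O)N(C(C)C)C(C)C)CCC(C)=C | intermediate
7 | lithium allyl boronate complex of 6 and 3 | C=CC[B-]1(OCC(C)(C)CO1)[C@H](OC(=O)N(C(C)C)C(C)C)CCC(C)=C.[Li+] | intermediate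
8 | 5,5-dimethyl-2-[(4R)-7-methylocta-1,7-dien-4-yl]-1,3,2-dioxaborinane | CC1(C)COB(OC1)[C@@H](CC=C)CCC(C)=C | intermediate
9 | 5,5-dimethyl-2-[(1R)-4-methylcyclohex-3-en-1-yl]-1,3,2-dioxaborinane | CC1(C)COB(OC1)[C@@H]2CCC(C)=CC2 | intermediate
10 | 6-methylhept-5-en-2-one (sulcatone) | CC(=O)CCC=C(C)C | starting material
11 | (2R)-6-methylhept-5-en-2-ol | C[C@@H](O)CCC=C(C)C | intermediate
12 | sodium (2R)-6-methylhept-5-en-2-olate | C[C@@H]([O-])CCC=C(C)C.[Na+] | intermediate
13 | (2R)-6-methylhept-5-en-2-yl 2,4,6-triisopropylbenzoate | C[C@@H](OC(=O)c1c(C(C)C)cc(C(C)C)cc1C(C)C)CCC=C(C)C | intermediate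
14 | (2R)-2-lithio-6-methylhept-5-en-2-yl 2,4,6-triisopropylbenzoate | C[C@@]([Li])(OC(=O)c1c(C(C)C)cc(C(C)C)cc1C(C)C)CCC=C(C)C | intermediate
15 | lithium cyclohexenyl boronate complex of 14 and 9 | C[C@@]([B-]1(OCC(C)(C)CO1)[C@@H]2CCC(C)=CC2)(OC(=O)c3c(C(C)C)cc(C(C)C)cc3C(C)C)CCC=C(C)C.[Li+] | intermediate
16 | 5,5-dimethyl-2-[(2S)-6-methyl-2-[(1R)-4-methylcyclohex-3-en-1-yl]hept-5-en-2-yl]-1,3,2-dioxaborinane | C[C@](B1OCC(C)(C)CO1)([C@@H]2CCC(C)=CC2)CCC=C(C)C | intermediate
17 | (2R)-6-methyl-2-[(1R)-4-methylcyclohex-3-en-1-yl]hept-5-en-2-ol ((R,R)-α-bisabolol) | C[C@](O)([C@@H]1CCC(C)=CC1)CCC=C(C)C | intermediate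
18 | side-chain bromonium ion of 17 (2,4,6-tribromophenolate salt) | C[C@](O)([C@@H]1CCC(C)=CC1)CC[C@@H]2[Br+]C2(C)C.[O-]c3c(Br)cc(Br)cc3Br | intermediate
19 | (3S,6R)-3-bromo-2,2,6-trimethyl-6-[(1R)-4-methylcyclohex-3-en-1-yl]oxane | CC1(C)O[C@@](C)([C@@H]2CCC(C)=CC2)CC[C@@H]1Br | intermediate
20 | (3S,6R)-3-bromo-2,2,6-trimethyl-6-[(1S,3R,6R)-6-methyl-7-oxabicyclo[4.1.0]heptan-3-yl]oxane | CC1(C)O[C@@](C)([C@@H]2CC[C@@]3(C)O[C@H]3C2)CC[C@@H]1Br | intermediate
21 | (1S,2S,5R)-2-bromo-5-[(2R,5S)-5-bromo-2,6,6-trimethyloxan-2-yl]-2-methylcyclohexan-1-ol | CC1(C)O[C@@](C)([C@@H]2CC[C@](C)(Br)[C@@H](O)C2)CC[C@@H]1Br | intermediate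
22 | chlorosulfite of 21 | CC1(C)O[C@@](C)([C@@H]2CC[C@](C)(Br)[C@@H](OS(Cl)=O)C2)CC[C@@H]1Br | intermediate
23 | ring-B bromonium chloride | CC1(C)O[C@@](C)([C@@H]2CC[C@]3(C)[Br+][C@@H]3C2)CC[C@@H]1Br.[Cl-] | intermediate
24 | deoxy isocaespitol, (3S,6R)-3-bromo-6-[(1R,3S,4S)-4-bromo-3-chloro-4-methylcyclohexyl]-2,2,6-trimethyloxane | CC1(C)O[C@@](C)([C@@H]2CC[C@](C)(Br)[C@@H](Cl)C2)CC[C@@H]1Br | target

**Step count and risks**

Total step count: 11. Longest linear sequence: 8 steps (steps 2, 3, 4, 7, 8, 9, 10, 11).

The three steps most likely to fail: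

Step 7. The hindered tertiary carbanion 14 may be captured too slowly by the secondary alkylboron centre of 9, so that it decomposes or loses configuration before the boronate forms, or the boronate may revert instead of rearranging. The fallback sets out from 9 and comes back to the route at 17 (through 16). It first joins ring-B C1 to a smaller, secondary carbenoid. Boronic ester 9 is homologated with ethyl N,N-diisopropylcarbamate lithiated by s-BuLi/(+)-sparteine (Et2O, −78 °C, then warming) to give 5,5-dimethyl-2-[(1S)-1-[(1R)-4-methylcyclohex-3-en-1-yl]ethyl]-1,3,2-dioxaborinane F1. Oxidation with NaOH/H2O2 gives (1S)-1-[(1R)-4-methylcyclohex-3-en-1-yl]ethan-1-ol F2, which is acylated as in step 6 to (1S)-1-[(1R)-4-methylcyclohex-3-en-1-yl]ethyl 2,4,6-triisopropylbenzoate F3. Lithiation of this ester (s-BuLi, TMEDA, CPME, −60 °C) and borylation with the unhindered primary boronic ester 5,5-dimethyl-2-(4-methylpent-3-en-1-yl)-1,3,2-dioxaborinane F4 (from 5-bromo-2-methylpent-2-ene through its Grignard reagent, B(OMe)3 and neopentyl glycol) should give, after migration of the primary group with inversion, the same tertiary boronic ester 16, which is oxidised to 17 as in step 7.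

Step 8. Bromonium transfer to the ring-B alkene followed by transannular capture by the hydroxyl, or 5-exo instead of 6-endo closure, may divert the cyclisation. The fallback sets out from 9 and comes back to the route at 19. The ring-B alkene is masked before the union. Boronic ester 9 is epoxidised with dimethyldioxirane (acetone, 0 °C) to 5,5-dimethyl-2-[(3R)-6-methyl-7-oxabicyclo[4.1.0]heptan-3-yl]-1,3,2-dioxaborinane F5 (both epoxide diastereomers). This is taken through the conditions of step 7 to (2R)-6-methyl-2-[(3R)-6-methyl-7-oxabicyclo[4.1.0]heptan-3-yl]hept-5-en-2-ol F6 and through those of step 8 to (3S,6R)-3-bromo-2,2,6-trimethyl-6-[(3R)-6-methyl-7-oxabicyclo[4.1.0]heptan-3-yl]oxane F7, in which no second alkene competes. Stereospecific deoxygenation (triphenylphosphine selenide, CF3CO2H, CH2Cl2) then restores the alkene and gives 19.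

Step 11. Chloride may attack the tertiary carbon of the bromonium ion (bromine migration to the secondary carbon), or the chlorosulfite may undergo base-induced elimination. The fallback sets out from 19 and comes back to the route at 24. It introduces the two halogens in the opposite order through the other epoxide. Shi epoxidation of 19 with the D-fructose-derived ketone should give the syn-epoxide (3S,6R)-3-bromo-2,2,6-trimethyl-6-[(1R,3R,6S)-6-methyl-7-oxabicyclo[4.1.0]heptan-3-yl]oxane F8. Pyridinium chloride in CHCl3 opens it trans-diaxially at the secondary carbon to (1S,2S,4R)-4-[(2R,5S)-5-bromo-2,6,6-trimethyloxan-2-yl]-2-chloro-1-methylcyclohexan-1-ol F9. Me3SiBr in CH2Cl2 at 0 °C then replaces the tertiary hydroxyl by bromide through the chlorine-bridged tertiary cation, with axial attack anti to chlorine, to give 24.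

**Further compounds**
F1 | step 7 | 5,5-dimethyl-2-[(1S)-1-[(1R)-4-methylcyclohex-3-en-1-yl]ethyl]-1,3,2-dioxaborinane | C[C@@H]([C@@H]1CCC(C)=CC1)B2OCC(C)(C)CO2
F2 | step 7 | (1S)-1-[(1R)-4-methylcyclohex-3-en-1-yl]ethan-1-ol | C[C@@H]([C@@H]1CCC(C)=CC1)O
F3 | step 7 | (1S)-1-[(1R)-4-methylcyclohex-3-en-1-yl]ethyl 2,4,6-triisopropylbenzoate | C[C@@H]([C@@H]1CCC(C)=CC1)OC(=O)c2c(C(C)C)cc(C(C)C)cc2C(C)C
F4 | step 7 | 5,5-dimethyl-2-(4-methylpent-3-en-1-yl)-1,3,2-dioxaborinane | CC(C)=CCCB1OCC(C)(C)CO1
F5 | step 8 | 5,5-dimethyl-2-[(3R)-6-methyl-7-oxabicyclo[4.1.0]heptan-3-yl]-1,3,2-dioxaborinane (both epoxide diastereomers) | CC1(C)COB(OC1)[C@@H]2CCC3(C)OC3C2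
F6 | step 8 | (2R)-6-methyl-2-[(3R)-6-methyl-7-oxabicyclo[4.1.0]heptan-3-yl]hept-5-en-2-ol (both epoxide diastereomers) | C[C@](O)([C@@H]1CCC2(C)OC2C1)CCC=C(C)C
F7 | step 8 | (3S,6R)-3-bromo-2,2,6-trimethyl-6-[(3R)-6-methyl-7-oxabicyclo[4.1.0]heptan-3-yl]oxane (both epoxide diastereomers) | CC1(C)O[C@@](C)([C@@H]2CCC3(C)OC3C2)CC[C@@H]1Br
F8 | step 11 | (3S,6R)-3-bromo-2,2,6-trimethyl-6-[(1R,3R,6S)-6-methyl-7-oxabicyclo[4.1.0]heptan-3-yl]oxane | CC1(C)O[C@@](C)([C@@H]2CC[C@]3(C)O[C@@H]3C2)CC[C@@H]1Br
F9 | step 11 | (1S,2S,4R)-4-[(2R,5S)-5-bromo-2,6,6-trimethyloxan-2-yl]-2-chloro-1-methylcyclohexan-1-ol | CC1(C)O[C@@](C)([C@@H]2CC[C@](C)(O)[C@@H](Cl)C2)CC[C@@H]1Br
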